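Free catalyst, single-handed, uses reagent to turn a racemate of left-handed and right-handed substrate into left-handed and right-handed product, while the racemization catalyst swaps the two substrates.

| flask | left-handed substrate | right-handed substrate | reagent | free catalyst | racemization catalyst | remark | time |
|---|---|---|---|---|---|---|---|
| eta | 1 M | 1 M | 2.2 M | 120 mM | 0.25 mM | run made earlier |  |
| delta | 1 M | 1 M | 2.2 M | 120 mM | 0.38 mM | run made earlier |  |
| flask | 1.0 M | 1.0 M | 2.20 M | 120 mM | 0.50 mM |  | 4.0 min |

| run | time / min | left-handed substrate / % | right-handed substrate / % |
|---|---|---|---|
| eta | 1.33 | 27.6 | 40.1 |
| eta | 2.50 | 28.0 | 36.2 |
| eta | 4.00 | 29.9 | 35.2 |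
| eta | 5.00 | 28.4 | 33.3 |
| delta | 0.417 | 33.4 | 44.7 |
| delta | 0.833 | 28.2 | 41.3 |
| delta | 2.00 | 29.2 | 37.0 |
| delta | 5.00 | 30.1 | 34.0 |

(standard deviation of a reading: 0.5 percentage points)

- free catalyst is single-handed; left-handed substrate and right-handed substrate are mirror images of each other, charged as a racemate, each of them at the stated concentration
- the analysis behind the earlier runs scatters by 0.5 percentage points, standard deviation
- an excess is the difference of the two amounts in percent of their sum
- an excess is below zero if the other one leads

- part of the left-handed substrate and right-handed substrate charged together that has reacted at 4.0 min
- excess of left-handed product over right-handed product in the product at 4.0 min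
- excess of right-handed substrate over left-handed substrate among what is left of the two at 4.0 min

In both earlier runs the sum of the two substrates falls fast and then stands near 63.6 % of the charge, the mean of the late readings. The flask has the same charges of free catalyst, reagent and substrates, so a first estimate is 36.4 % reacted.

Has the reagent run out? No. If reagent and substrate react one to one, that sum leaves 66.9 % of the reagent. A reversible step, however, is a rival reading of the same stall, and the two runs, with one catalyst charge, leave the choice between it and a dying catalyst open. The reckoning therefore assumes first-order loss of free catalyst, and a different charge is the test.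

Fractions left then carry the argument. The integrated second-order law, with the substrates taken roughly as one pool, makes the logarithm of reagent fraction left over substrate fraction left grow in step with free catalyst summed over time. Late readings put it at 0.0507, called the catalyst dose.

But is the flask at its stall by 4.0 min? In the delta run at 0.417 min, the sum 78.1 % gives a dose of 0.0252. That reads as a decay time of 0.607 min, so by this estimate from scattered readings about 0.137 % of the dose remains undelivered at 4.0 min.

The dose says nothing of the split. Still, in that delta reading the substrate gap is already 51.6 % of what has reacted, and swapping narrows such a gap, so the estimate for the product excess in the delta run at that moment lies above this figure.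

The forecast gave 36.5 %, 18 % and 6 %, adding of the second that this “value is poorly constrained”. The flask gives 36.0 %, 82.5 % and 6.36 %.

    reagent + free catalyst + left-handed substrate → free catalyst + left-handed product (k = 0.120 L² mol⁻² s⁻¹)
    reagent + free catalyst + right-handed substrate → free catalyst + right-handed product (k = 0.00930 L² mol⁻² s⁻¹)
    left-handed substrate + racemization catalyst ⇌ right-handed substrate + racemization catalyst, rate k3*[racemization catalyst]*[left-handed substrate] forward; the back reaction follows from the equilibrium constant (k = 110 L mol⁻¹ s⁻¹)
    2 racemization catalyst ⇌ resting dimer (K = 3.80 × 10⁵ L mol⁻¹, k = 130 L mol⁻¹ s⁻¹)
    free catalyst → spent catalyst (k = 0.0280 s⁻¹)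

The main reason the flask stands at 36.0 % is the conversion of free catalyst into spent catalyst: spent catalyst is 99.9 % of the catalyst charged at 4.00 min, and the same run without that step reaches 75.1 % at that time. This flask's own dose is 0.0498; scaled by 1.67 for the neighbour with 0.20 M of free catalyst, it gives 48.8 % reacted. That neighbour has reacted 47.3 %.

(The data are calculated for an exercise, and the scatter is random.)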